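**Retrosynthetic overview**

- Target 8 is methyl shikimate (one cyclohexene ring; C1 bears CO2Me, C1=C2) with the same (E)-3-methylpent-2-enoate on O3 and O5 and a free hydroxyl on C4.
- Feature: C3 and C5 carry identical ester oxygens and each lies beside a ring carbon at aldehyde oxidation level (C2, the alkene CH; C4, the carbinol). C2–C3 and C4–C5 are therefore two copies of one acyloxyacetaldehyde, and C6–C1(CO2Me) is an acrylate.
- Disconnections: C1=C2 (intramolecular Horner–Wadsworth–Emmons), C3–C4 (proline aldol), C5–C6 (enamine Michael addition). This leads to two molecules of aldehyde 4 and phosphonoacrylate 5; the only ring is closed last, in the same flask.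
- Aldehyde 4 comes from acid 1 by carboxylate alkylation with bromoacetal 2 and acetal hydrolysis.

Key step: step 3

Assumption: acid 1 is bought as the geometrically pure E isomer.
Assumption: aldehyde 4 reacts with the silyl ether amine through its E-enamine (acyloxy group trans to nitrogen), as simple aldehydes do; should the Z-enamine carry the reaction, the (R)-configured amine is used in its place.

**Step 1**
Reactants: 1 (E)-3-methylpent-2-enoic acid; 2 bromoacetaldehyde diethyl acetal
Product: 3 2,2-diethoxyethyl (E)-3-methylpent-2-enoate
Conditions: Cs2CO3 (1.2 equiv), NaI (10 mol %), 2 (1.5 equiv), DMF, 90 °C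
Reagents that add atoms: none
Why: SN2 O-alkylation of the cesium carboxylate (iodide-assisted) forms the ester without any acyl activation, so neither ketene-type deconjugation nor scrambling of the E double bond is expected.

**Step 2**
Reactants: 3 2,2-diethoxyethyl (E)-3-methylpent-2-enoate
Product: 4 2-oxoethyl (E)-3-methylpent-2-enoate
Conditions: TFA/H2O (9:1), CH2Cl2, 0 °C to rt; NaHCO3 work-up; dried by toluene azeotrope and used at once
Reagents that add atoms: water, O
Why: Acid-catalysed acetal hydrolysis; aqueous TFA is chosen because the β-acyloxy group slows oxocarbenium formation, and the hindered conjugated ester should survive it.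

**Step 3**
Reactants: 4 2-oxoethyl (E)-3-methylpent-2-enoate (two molecules enter the product); 5 trimethyl 2-phosphonoacrylate
Product: 8 methyl (3R,4S,5R)-4-hydroxy-3,5-bis{[(E)-3-methylpent-2-enoyl]oxy}cyclohex-1-ene-1-carboxylate, via Michael adduct 6 (not isolated), via aldol adduct 7 (not isolated)
Conditions: 5 (1 equiv), 4 (1.2 equiv), (S)-α,α-diphenylprolinol trimethylsilyl ether (10 mol %), PhCO2H (10 mol %), CH2Cl2, 0 °C to rt; then (S)-proline (30 mol %), DMF, 4 °C, 4 (2 equiv) added by syringe pump over 24 h; then LiCl (3 equiv), iPr2NEt (2 equiv), MeCN, 0 °C; pH 7 buffer work-up, chromatography on buffered silica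
Reagents that add atoms: none
Why: Proposed new method: the silyl ether amine converts 4 into an enamine that adds, through the face remote from its CPh2(OSiMe3) group, to the doubly activated alkene of 5 (C5–C6), and the stabilised carbanion is protonated to give 6; (S)-proline then forms the enamine of the slowly added second molecule of 4, which attacks the aldehyde of 6 in the carboxylic-acid-bridged chair-like transition state (C3–C4, anti aldol 7); LiCl/iPr2NEt finally deprotonates C1, which adds to the C2 aldehyde and expels dimethyl phosphate (C1=C2, intramolecular Horner–Wadsworth–Emmons). The closest known reaction types are diarylprolinol silyl ether Michael additions of aldehydes to 2-phosphonoacrylates, proline cross-aldol reactions of α-alkoxyacetaldehydes and intramolecular Horner–Wadsworth–Emmons closures to cyclohexenecarboxylates; an α-acyloxyacetaldehyde as proline enamine donor and the union of the three events in one flask are not established. The single ring closes in the last event by 6-exo-trig attack of the C1 carbanion on the C2 carbonyl followed by loss of phosphate, so the ring alkene has no geometrical alternative. C5 (R) is set by the shielding amine; C4 (S) and C3 (S in 7, R in 8 only because the priorities change on olefination) are set by (S)-proline with its usual aldehyde-face and anti preference; the epimeric phosphonate carbon is destroyed. The step needs the 3,4-anti/4,5-syn array (a catalyst-controlled aldol against the Felkin–Anh bias of the α-acyloxy aldehyde 6, a sense in which proline enamines are known to follow the catalyst with chiral α-oxy aldehydes), cross- over homo-aldol, and no acyl shift to O4; these are served by 6 being α-branched and so unable to act as donor, by its aldehyde being activated by the α-ester oxygen while the donor is kept dilute, and by both esters being hindered β,β-disubstituted enoates that resist aminolysis and migrate slowly in the short, cold base stage. A minor enantiomer at C5 should be carried into the separable 5-epimer and not into the enantiomer of 8, so the two catalyst-controlled events reinforce the enantiopurity.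

**Compound list**

1 | (E)-3-methylpent-2-enoic acid | CC/C(C)=C/C(=O)O | starting material
2 | bromoacetaldehyde diethyl acetal (2-bromo-1,1-diethoxyethane) | CCOC(CBr)OCC | starting material
3 | 2,2-diethoxyethyl (E)-3-methylpent-2-enoate | CC/C(C)=C/C(=O)OCC(OCC)OCC | intermediate
4 | 2-oxoethyl (E)-3-methylpent-2-enoate | CC/C(C)=C/C(=O)OCC=O | intermediate
5 | trimethyl 2-phosphonoacrylate (methyl 2-(dimethoxyphosphoryl)prop-2-enoate) | C=C(C(=O)OC)P(=O)(OC)OC | starting material
6 | methyl (4R)-2-(dimethoxyphosphoryl)-4-{[(E)-3-methylpent-2-enoyl]oxy}-5-oxopentanoate (both epimers at C2) | COC(=O)C(P(=O)(OC)OC)C[C@@H](OC(=O)/C=C(\C)CC)C=O | intermediate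
7 | methyl (4R,5S,6S)-2-(dimethoxyphosphoryl)-5-hydroxy-4,6-bis{[(E)-3-methylpent-2-enoyl]oxy}-7-oxoheptanoate (both epimers at C2) | CC/C(C)=C/C(=O)O[C@H](C=O)[C@@H](O)[C@H](OC(=O)/C=C(\C)CC)CC(C(=O)OC)P(=O)(OC)OC | intermediate
8 | methyl (3R,4S,5R)-4-hydroxy-3,5-bis{[(E)-3-methylpent-2-enoyl]oxy}cyclohex-1-ene-1-carboxylate | CC/C(C)=C/C(=O)O[C@@H]1C=C(C(=O)OC)C[C@@H](OC(=O)/C=C(\C)CC)[C@@H]1O | target

Total step count: 3
Longest linear sequence: 3 steps (1 → 3 → 4 → 8)

**Steps most likely to fail**

1. Step 3. Several processes may defeat it:
   - the ester-bearing aldehyde may not form or use a proline enamine, or may homo-dimerise faster than it adds to 6;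
   - the Felkin–Anh bias may override the catalyst and give the 4-epimer;
   - selectivity at C5 may erode through a Z-enamine;
   - base may shift an acyl group to O4.

   Fallback (known chemistry): the ring is taken from the chiral pool and only the esters are made, setting out from acid 1 and returning at 8.
   - Commercial (−)-shikimic acid F1 is esterified (MeOH, camphorsulfonic acid, reflux) to methyl shikimate F2.
   - TBSCl/imidazole in DMF silylates the two less hindered hydroxyls and should leave the doubly flanked 4-OH, giving methyl 3,5-bis-O-(tert-butyldimethylsilyl)shikimate F3.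
   - 2-Methoxypropene with pyridinium p-toluenesulfonate caps O4, giving methyl 3,5-bis-O-(tert-butyldimethylsilyl)-4-O-(2-methoxypropan-2-yl)shikimate F4.
   - Bu4NF in THF frees the diol, methyl 4-O-(2-methoxypropan-2-yl)shikimate F5.
   - Acid 1 with EDC·HCl and DMAP in CH2Cl2 acylates O3 and O5 to methyl 4-O-(2-methoxypropan-2-yl)-3,5-bis-O-[(E)-3-methylpent-2-enoyl]shikimate F6.
   - Pyridinium p-toluenesulfonate in MeOH at 0 °C removes the acetal under mildly acidic conditions, where acyl shifts are slow, to give 8.

2. Step 2. Hydrolysis of the acetal beside the acyloxy group may be slow, and long exposure to acid may bring hydrate or oligomer formation or isomerisation of the enoate. Fallback: the acetal is avoided, setting out from acid 1 and returning at 4. Acid 1 is coupled with excess ethylene glycol (EDC·HCl, DMAP, CH2Cl2) to 2-hydroxyethyl (E)-3-methylpent-2-enoate F7, which is oxidised with Dess–Martin periodinane (NaHCO3, CH2Cl2, 0 °C) to 4.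

3. Step 1. Displacement at the β-dialkoxy bromide may be sluggish, and the heat needed may scramble the double bond geometry or move the double bond through the dienolate. Fallback: setting out from acid 1 and returning at 3, the ester is made by Mitsunobu esterification with commercial 2,2-diethoxyethanol (PPh3, diisopropyl azodicarboxylate, THF, 0 °C to rt), which activates the alcohol under neutral conditions and forms no new intermediate.

**Further compounds**

F1 | step 3 | (−)-shikimic acid (bought) | O[C@@H]1C=C(C(=O)O)C[C@@H](O)[C@@H]1O
F2 | step 3 | methyl shikimate | O[C@@H]1C=C(C(=O)OC)C[C@@H](O)[C@@H]1O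
F3 | step 3 | methyl 3,5-bis-O-(tert-butyldimethylsilyl)shikimate | CC(C)(C)[Si](C)(C)O[C@@H]1C=C(C(=O)OC)C[C@@H](O[Si](C)(C)C(C)(C)C)[C@@H]1O
F4 | step 3 | methyl 3,5-bis-O-(tert-butyldimethylsilyl)-4-O-(2-methoxypropan-2-yl)shikimate | CC(C)(C)[Si](C)(C)O[C@@H]1C=C(C(=O)OC)C[C@@H](O[Si](C)(C)C(C)(C)C)[C@@H]1OC(C)(C)OC
F5 | step 3 | methyl 4-O-(2-methoxypropan-2-yl)shikimate | O[C@@H]1C=C(C(=O)OC)C[C@@H](O)[C@@H]1OC(C)(C)OC
F6 | step 3 | methyl 4-O-(2-methoxypropan-2-yl)-3,5-bis-O-[(E)-3-methylpent-2-enoyl]shikimate | CC/C(C)=C/C(=O)O[C@@H]1C=C(C(=O)OC)C[C@@H](OC(=O)/C=C(\C)CC)[C@@H]1OC(C)(C)OC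
F7 | step 2 | 2-hydroxyethyl (E)-3-methylpent-2-enoate | CC/C(C)=C/C(=O)OCCO
F0 | step 1 | none | none
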